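**Plan**

- Retrosynthesis: the seven O–CH3 bonds are cut last. Before that, the ten aryl C–OH bonds on rings A, B, C, E and F are cut back to ten formyl groups. The five diaryl ether bonds at formyl-flanked carbons are then cut as fluoride displacements, and the one unactivated ether bond, O(C6 of ring D)–C1 of ring E, as a copper-catalysed coupling.
- Enabling feature: rings are lettered A (2,4,6-trioxygenated end) to G (3,4,5-trioxygenated end). On rings A, B, C, E and F each ether-bearing carbon lies between two C–OH carbons, ten in all. Written as C–CHO, these carbons activate a fluorine on the carbon between them and later become C–OH by Dakin oxidation.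
- Building blocks: no ring is constructed. 5-Bromo-2-fluorobenzaldehyde supplies rings A, B, C, E and F through one acetal-masked monomer family, in which the fluorine is inert until the acetals are hydrolysed. 3,4,5-Trimethoxyphenol supplies rings D and G.
- Order of joining: A+B, then C; separately D+E by Ullmann coupling; union of D with C; then F; then G. Tenfold Dakin oxidation and global demethylation follow.
- Stereochemistry: the target has no stereocentre and none is created.

Key step: step 16

Remark: ring D is numbered C1 (oxygen to ring C), C2 (H), C3–C5 (three oxygens), C6 (oxygen to ring E). 5-Bromo-2-fluorobenzaldehyde is taken as a catalogue compound. Dimethyl acetals are hydrolysed in the flask of the preceding substitution, and the acetal intermediates are numbered.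

**Route**

Step 1
Reactants: 1 5-bromo-2-fluorobenzaldehyde
Product: 2 4-bromo-2-(dimethoxymethyl)-1-fluorobenzene
Conditions: HC(OMe)3, TsOH (cat.), MeOH, reflux; NaHCO3
Reagents that add atoms: trimethyl orthoformate, SMILES COC(OC)OC; methanol, SMILES CO
Why: Acid-catalysed acetalisation, driven by the orthoformate as water scavenger, should mask the formyl group so that the following lithiation meets no electrophile.

Step 2
Reactants: 2 4-bromo-2-(dimethoxymethyl)-1-fluorobenzene
Product: 5 5-bromo-3-(dimethoxymethyl)-2-fluorobenzaldehyde, via aryllithium 3 (not isolated), via lithium hemiaminal alkoxide 4 (not isolated)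
Conditions: LiN(iPr)2, THF, −78 °C; DMF, −78 °C; sat. aq. NH4Cl
Reagents that add atoms: N,N-dimethylformamide, SMILES CN(C)C=O
Why: Directed ortho-lithiation and formylation: fluorine acidifies its free ortho position far more than bromine or the acetal acidify theirs, so the amide base should deprotonate there at −78 °C (cold enough to hold back LiF loss to the aryne), and the DMF adduct collapses to the aldehyde on work-up.

Step 3
Reactants: 5 5-bromo-3-(dimethoxymethyl)-2-fluorobenzaldehyde
Product: 6 5-bromo-1,3-bis(dimethoxymethyl)-2-fluorobenzene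
Conditions: HC(OMe)3, TsOH (cat.), MeOH, 50 °C; Et3N
Reagents that add atoms: trimethyl orthoformate, SMILES COC(OC)OC; methanol, SMILES CO
Why: A second acetalisation of the same kind leaves the fluorine without any activating group, so the aryl bromide can be taken through organolithium and copper chemistry.

Step 4
Reactants: 6 5-bromo-1,3-bis(dimethoxymethyl)-2-fluorobenzene
Product: 9 3,5-bis(dimethoxymethyl)-4-fluorophenol, via aryllithium 7 (not isolated), via lithium aryltrimethoxyborate 8 (not isolated)
Conditions: n-BuLi, THF, −78 °C; B(OMe)3, −78 °C → rt; 30% H2O2, aq. NaOH, 0 °C; work-up at pH 7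
Reagents that add atoms: hydrogen peroxide, SMILES OO; trimethyl borate, SMILES COB(OC)OC (boron and methoxy groups of intermediate 8 only)
Why: Bromine–lithium exchange, borylation and oxidative hydroxydeboronation with alkaline peroxide should turn C–Br into C–OH, with the acetals and the dormant fluorine untouched under these basic conditions.

Step 5
Reactants: 9 3,5-bis(dimethoxymethyl)-4-fluorophenol
Product: 11 2-fluoro-5-methoxyisophthalaldehyde, via anisole bis-acetal 10 (not isolated)
Conditions: MeI, K2CO3, DMF, rt; then 2 M HCl, THF, rt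
Reagents that add atoms: iodomethane, SMILES CI; water, SMILES O
Why: Williamson etherification of the phenoxide followed by acid hydrolysis of both dimethyl acetals gives the ring A monomer and switches its fluorine on for substitution.

Step 6
Reactants: 11 2-fluoro-5-methoxyisophthalaldehyde; 9 3,5-bis(dimethoxymethyl)-4-fluorophenol (1.0 equiv)
Product: 13 2-(4-fluoro-3,5-diformylphenoxy)-5-methoxyisophthalaldehyde, via A–B acetal fluoride 12 (not isolated)
Conditions: K2CO3, DMF, 50 °C; then 2 M HCl, THF, rt
Reagents that add atoms: water, SMILES O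
Why: Nucleophilic aromatic substitution by addition–elimination: the fluorine of 11 sits between two ortho formyl groups that stabilise the Meisenheimer adduct, whereas the fluorine of 9 stays inert until the acid treatment hydrolyses its acetals, so exactly one unit should be added.

Step 7
Reactants: 13 2-(4-fluoro-3,5-diformylphenoxy)-5-methoxyisophthalaldehyde; 9 3,5-bis(dimethoxymethyl)-4-fluorophenol (1.0 equiv)
Product: 15 5-[4-(2,6-diformyl-4-methoxyphenoxy)-3,5-diformylphenoxy]-2-fluoroisophthalaldehyde, via A–B–C acetal fluoride 14 (not isolated)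
Conditions: K2CO3, DMF, 50 °C; then 2 M HCl, THF, rt
Reagents that add atoms: water, SMILES O
Why: The same SNAr and unmasking cycle adds ring C, and since fluoride leaves far faster than the aryloxide at the already formed formyl-flanked ether carbon the chain should grow without exchange.

Step 8
Reactants: 16 3,4,5-trimethoxyphenol
Product: 17 6-hydroxy-2,3,4-trimethoxybenzaldehyde
Conditions: MgCl2, Et3N, (CH2O)n, MeCN, reflux; 1 M HCl
Reagents that add atoms: paraformaldehyde (formaldehyde), SMILES C=O
Why: Casnati–Skattebøl ortho-formylation through the magnesium phenoxide is ortho-specific, and the two ortho positions of 16 are equivalent.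

Step 9
Reactants: 17 6-hydroxy-2,3,4-trimethoxybenzaldehyde
Product: 18 6-(benzyloxy)-2,3,4-trimethoxybenzaldehyde
Conditions: BnBr, K2CO3, DMF, 60 °C
Reagents that add atoms: benzyl bromide, SMILES BrCc1ccccc1
Why: Williamson benzylation protects the oxygen destined for ring C, which keeps the two neighbouring oxygens of ring D distinguishable.

Step 10
Reactants: 18 6-(benzyloxy)-2,3,4-trimethoxybenzaldehyde
Product: 20 6-(benzyloxy)-2,3,4-trimethoxyphenol, via aryl formate 19 (not isolated)
Conditions: mCPBA, CH2Cl2, 0 °C → rt; then K2CO3 (cat.), MeOH, rt, argon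
Reagents that add atoms: 3-chloroperbenzoic acid, SMILES O=C(OO)c1cccc(Cl)c1
Why: Dakin (Baeyer–Villiger-type) oxidation: on this tetraoxygenated ring the aryl group migrates readily to give the formate, and mild methanolysis frees the phenol that will carry ring E.

Step 11
Reactants: 20 6-(benzyloxy)-2,3,4-trimethoxyphenol; 6 5-bromo-1,3-bis(dimethoxymethyl)-2-fluorobenzene
Product: 21 1-(benzyloxy)-2-[3,5-bis(dimethoxymethyl)-4-fluorophenoxy]-3,4,5-trimethoxybenzene
Conditions: CuI (10 mol%), picolinic acid (20 mol%), K3PO4, DMSO, 90 °C, argon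
Reagents that add atoms: none
Why: Ullmann diaryl ether synthesis with CuI and picolinic acid, a ligand system suited to di-ortho-substituted phenols, should engage only the C–Br bond of 6 because its fluorine is not activated, and it is run before any formyl-flanked ether exists.

Step 12
Reactants: 21 1-(benzyloxy)-2-[3,5-bis(dimethoxymethyl)-4-fluorophenoxy]-3,4,5-trimethoxybenzene
Product: 22 2-[3,5-bis(dimethoxymethyl)-4-fluorophenoxy]-3,4,5-trimethoxyphenol
Conditions: H2 (1 atm), Pd/C, EtOAc, rt
Reagents that add atoms: none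
Why: Hydrogenolysis of the benzyl ether spares aryl fluoride, acetals and methyl ethers, and it frees O1 of ring D only when the neighbouring oxygen already bears the non-activated ring E, so ring D never holds a free phenoxide beside a formyl-activated aryl ether that could migrate (Smiles rearrangement).

Step 13
Reactants: 22 2-[3,5-bis(dimethoxymethyl)-4-fluorophenoxy]-3,4,5-trimethoxyphenol (1.0 equiv); 15 5-[4-(2,6-diformyl-4-methoxyphenoxy)-3,5-diformylphenoxy]-2-fluoroisophthalaldehyde
Product: 24 A–E octaaldehyde fluoride (aryl group of 15 on O1 of ring D; ring E as 4-fluoro-3,5-diformylphenyl on O6), via A–E acetal fluoride 23 (not isolated)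
Conditions: K2CO3, DMF, 45 °C; then 2 M HCl, THF, rt
Reagents that add atoms: water, SMILES O
Why: SNAr union of the two halves: the electron-rich ring D phenoxide displaces the fluoride between the two formyl groups of ring C, and the acid treatment then unmasks ring E for the next addition.

Step 14
Reactants: 24 A–E octaaldehyde fluoride; 9 3,5-bis(dimethoxymethyl)-4-fluorophenol (1.0 equiv)
Product: 26 A–F decaaldehyde fluoride (ring F as 4-fluoro-3,5-diformylphenoxy on the former C–F carbon of ring E), via A–F acetal fluoride 25 (not isolated)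
Conditions: K2CO3, DMF, 45 °C; then 2 M HCl, THF, rt
Reagents that add atoms: water, SMILES O
Why: The SNAr and unmasking cycle used in steps 6 and 7 adds ring F at the formyl-flanked fluorine of ring E.

Step 15
Reactants: 26 A–F decaaldehyde fluoride; 16 3,4,5-trimethoxyphenol
Product: 27 decaaldehyde heptamer (ten formyl groups on rings A B C E F; seven methyl ethers on rings A D G)
Conditions: K2CO3, DMF, 45 °C
Reagents that add atoms: none
Why: SNAr of 3,4,5-trimethoxyphenoxide at the last formyl-flanked fluorine caps the chain with ring G.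

Step 16
Reactants: 27 decaaldehyde heptamer
Product: 29 decaphenol heptamethyl ether (two free hydroxyls on each of rings A B C E F), via decaformate 28 (not isolated)
Conditions: mCPBA (25 equiv), CH2Cl2, 0 °C → 35 °C; Me2S; then 1.25 M HCl in MeOH, rt, argon
Reagents that add atoms: 3-chloroperbenzoic acid, SMILES O=C(OO)c1cccc(Cl)c1
Why: Dakin oxidation (Baeyer–Villiger oxidation of an aryl aldehyde): the peracid adds to each formyl group to give a Criegee adduct, the aryl carbon shifts from carbon to oxygen with loss of 3-chlorobenzoate, and the resulting aryl formate is cleaved by acidic methanol to the phenol and methyl formate. The closest known reaction is the peracid oxidation of 2-aryloxybenzaldehydes, themselves made by fluoride displacement, to 2-aryloxyphenols; here it should run at ten sites of one molecule. No ring is closed and no stereocentre is formed. The selectivity needed is aryl over hydride migration at every formyl group, and it is secured by the diaryl ether oxygen on the carbon ortho to each formyl-bearing carbon, whose lone pair supports the migrating ipso carbon. Holding the products as formates until all ten groups have reacted, and freeing the phenols only under acid and argon, should keep the increasingly oxygenated rings from further oxidation, while rings D and G stay shielded as methyl ethers.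

Step 17
Reactants: 29 decaphenol heptamethyl ether
Product: 30 CNP0304148.0
Conditions: BBr3 (excess), CH2Cl2, −78 °C → rt; MeOH, then H2O, 0 °C
Reagents that add atoms: none
Why: Lewis-acid ether cleavage with BBr3 removes all seven methyl groups by bromide attack on the O-methyl carbon of the boron-complexed ethers, whereas the diaryl ether bonds offer no sp3 carbon and should stay intact.

**Compound list**

1 | 5-bromo-2-fluorobenzaldehyde | O=Cc1cc(Br)ccc1F | starting material
2 | 4-bromo-2-(dimethoxymethyl)-1-fluorobenzene | COC(OC)c1cc(Br)ccc1F | intermediate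
3 | [5-bromo-3-(dimethoxymethyl)-2-fluorophenyl]lithium (not isolated) | COC(OC)c1cc(Br)cc([Li])c1F | intermediate
4 | lithium hemiaminal alkoxide from 3 and DMF (not isolated) | COC(OC)c1cc(Br)cc(C(O[Li])N(C)C)c1F | intermediate
5 | 5-bromo-3-(dimethoxymethyl)-2-fluorobenzaldehyde | COC(OC)c1cc(Br)cc(C=O)c1F | intermediate
6 | 5-bromo-1,3-bis(dimethoxymethyl)-2-fluorobenzene (ring E unit) | COC(OC)c1cc(Br)cc(C(OC)OC)c1F | intermediate
7 | [3,5-bis(dimethoxymethyl)-4-fluorophenyl]lithium (not isolated) | COC(OC)c1cc([Li])cc(C(OC)OC)c1F | intermediate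
8 | lithium [3,5-bis(dimethoxymethyl)-4-fluorophenyl]trimethoxyborate (not isolated) | [Li+].CO[B-](OC)(OC)c1cc(C(OC)OC)c(F)c(C(OC)OC)c1 | intermediate
9 | 3,5-bis(dimethoxymethyl)-4-fluorophenol (unit for rings B, C and F) | COC(OC)c1cc(O)cc(C(OC)OC)c1F | intermediate
10 | 1,3-bis(dimethoxymethyl)-2-fluoro-5-methoxybenzene (not isolated) | COc1cc(C(OC)OC)c(F)c(C(OC)OC)c1 | intermediate
11 | 2-fluoro-5-methoxyisophthalaldehyde (ring A unit) | COc1cc(C=O)c(F)c(C=O)c1 | intermediate
12 | 2-[3,5-bis(dimethoxymethyl)-4-fluorophenoxy]-5-methoxyisophthalaldehyde (A–B acetal fluoride, not isolated) | COc1cc(C=O)c(Oc2cc(C(OC)OC)c(F)c(C(OC)OC)c2)c(C=O)c1 | intermediate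
13 | 2-(4-fluoro-3,5-diformylphenoxy)-5-methoxyisophthalaldehyde (A–B tetraaldehyde fluoride) | COc1cc(C=O)c(Oc2cc(C=O)c(F)c(C=O)c2)c(C=O)c1 | intermediate
14 | 2-{4-[3,5-bis(dimethoxymethyl)-4-fluorophenoxy]-2,6-diformylphenoxy}-5-methoxyisophthalaldehyde (A–B–C acetal fluoride, not isolated) | COc1cc(C=O)c(Oc2cc(C=O)c(Oc3cc(C(OC)OC)c(F)c(C(OC)OC)c3)c(C=O)c2)c(C=O)c1 | intermediate
15 | 5-[4-(2,6-diformyl-4-methoxyphenoxy)-3,5-diformylphenoxy]-2-fluoroisophthalaldehyde (A–B–C hexaaldehyde fluoride) | COc1cc(C=O)c(Oc2cc(C=O)c(Oc3cc(C=O)c(F)c(C=O)c3)c(C=O)c2)c(C=O)c1 | intermediate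
16 | 3,4,5-trimethoxyphenol | COc1cc(O)cc(OC)c1OC | starting material
17 | 6-hydroxy-2,3,4-trimethoxybenzaldehyde | COc1cc(O)c(C=O)c(OC)c1OC | intermediate
18 | 6-(benzyloxy)-2,3,4-trimethoxybenzaldehyde | COc1cc(OCc2ccccc2)c(C=O)c(OC)c1OC | intermediate
19 | 6-(benzyloxy)-2,3,4-trimethoxyphenyl formate (not isolated) | COc1cc(OCc2ccccc2)c(OC=O)c(OC)c1OC | intermediate
20 | 6-(benzyloxy)-2,3,4-trimethoxyphenol | COc1cc(OCc2ccccc2)c(O)c(OC)c1OC | intermediate
21 | 1-(benzyloxy)-2-[3,5-bis(dimethoxymethyl)-4-fluorophenoxy]-3,4,5-trimethoxybenzene (benzyl-protected D–E ether) | COc1cc(OCc2ccccc2)c(Oc2cc(C(OC)OC)c(F)c(C(OC)OC)c2)c(OC)c1OC | intermediate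
22 | 2-[3,5-bis(dimethoxymethyl)-4-fluorophenoxy]-3,4,5-trimethoxyphenol (D–E phenol) | COc1cc(O)c(Oc2cc(C(OC)OC)c(F)c(C(OC)OC)c2)c(OC)c1OC | intermediate
23 | A–E acetal fluoride: aryl group of 15 on O1 of ring D, ring E as 3,5-bis(dimethoxymethyl)-4-fluorophenyl on O6 (not isolated) | COc1cc(C=O)c(Oc2cc(C=O)c(Oc3cc(C=O)c(Oc4cc(OC)c(OC)c(OC)c4Oc4cc(C(OC)OC)c(F)c(C(OC)OC)c4)c(C=O)c3)c(C=O)c2)c(C=O)c1 | intermediate
24 | A–E octaaldehyde fluoride: as 23 with ring E as 4-fluoro-3,5-diformylphenyl | COc1cc(C=O)c(Oc2cc(C=O)c(Oc3cc(C=O)c(Oc4cc(OC)c(OC)c(OC)c4Oc4cc(C=O)c(F)c(C=O)c4)c(C=O)c3)c(C=O)c2)c(C=O)c1 | intermediate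
25 | A–F acetal fluoride: ring F as 3,5-bis(dimethoxymethyl)-4-fluorophenoxy on the formyl-flanked carbon of ring E (not isolated) | COc1cc(C=O)c(Oc2cc(C=O)c(Oc3cc(C=O)c(Oc4cc(OC)c(OC)c(OC)c4Oc4cc(C=O)c(Oc5cc(C(OC)OC)c(F)c(C(OC)OC)c5)c(C=O)c4)c(C=O)c3)c(C=O)c2)c(C=O)c1 | intermediate
26 | A–F decaaldehyde fluoride: as 25 with ring F as 4-fluoro-3,5-diformylphenoxy | COc1cc(C=O)c(Oc2cc(C=O)c(Oc3cc(C=O)c(Oc4cc(OC)c(OC)c(OC)c4Oc4cc(C=O)c(Oc5cc(C=O)c(F)c(C=O)c5)c(C=O)c4)c(C=O)c3)c(C=O)c2)c(C=O)c1 | intermediate
27 | decaaldehyde heptamer: two formyl groups flanking the ether carbon on each of rings A, B, C, E and F; OMe on ring A (para), three OMe on ring D and on ring G | COc1cc(C=O)c(Oc2cc(C=O)c(Oc3cc(C=O)c(Oc4cc(OC)c(OC)c(OC)c4Oc4cc(C=O)c(Oc5cc(C=O)c(Oc6cc(OC)c(OC)c(OC)c6)c(C=O)c5)c(C=O)c4)c(C=O)c3)c(C=O)c2)c(C=O)c1 | intermediate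
28 | decaformate: every formyl group of 27 replaced by formyloxy (not isolated) | COc1cc(OC=O)c(Oc2cc(OC=O)c(Oc3cc(OC=O)c(Oc4cc(OC)c(OC)c(OC)c4Oc4cc(OC=O)c(Oc5cc(OC=O)c(Oc6cc(OC)c(OC)c(OC)c6)c(OC=O)c5)c(OC=O)c4)c(OC=O)c3)c(OC=O)c2)c(OC=O)c1 | intermediate
29 | decaphenol heptamethyl ether: every formyl group of 27 replaced by hydroxyl | COc1cc(O)c(Oc2cc(O)c(Oc3cc(O)c(Oc4cc(OC)c(OC)c(OC)c4Oc4cc(O)c(Oc5cc(O)c(Oc6cc(OC)c(OC)c(OC)c6)c(O)c5)c(O)c4)c(O)c3)c(O)c2)c(O)c1 | intermediate
30 | CNP0304148.0 (heptameric phlorotannin, all seventeen hydroxyls free) | Oc1cc(O)c(Oc2cc(O)c(Oc3cc(O)c(Oc4cc(O)c(O)c(O)c4Oc4cc(O)c(Oc5cc(O)c(Oc6cc(O)c(O)c(O)c6)c(O)c5)c(O)c4)c(O)c3)c(O)c2)c(O)c1 | target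

**Totals and risks**

Total step count: 17. Longest linear sequence: 12 steps (steps 1–7, then 13–17).

Steps most likely to fail:

1. Step 16 (tenfold Dakin oxidation). Hydride migration may compete with aryl migration at formyl groups whose ring still carries a second, electron-withdrawing formyl group, which would give carboxylic acids. The oxidation may also stall short of ten sites, or excess peracid may hydroxylate the trimethoxylated rings D and G. The fallback changes the oxidation level so that no migrating hydrogen remains. It sets out from 27: tenfold Grignard addition of MeMgBr (THF, −78 °C) should give the deca(1-hydroxyethyl) compound F1, a mixture of stereoisomers of no consequence. Oxidation with Dess–Martin periodinane (CH2Cl2, rt) should give the decaacetyl compound F2. Baeyer–Villiger oxidation (mCPBA, CF3CO2H cat., CH2Cl2), in which only aryl or methyl can migrate and aryl is preferred, should give the decaacetate F3. Methanolysis (HCl in MeOH, argon) returns to the route at 29.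

2. Step 11 (Ullmann coupling). A phenoxide flanked by benzyloxy and methoxy groups may bind copper through its neighbouring oxygens and couple slowly, so that protodebromination of 6 and oxidative degradation of the electron-rich phenol take over. The fallback replaces the aryl halide by an arylboron partner in an oxidative Chan–Lam coupling, which accepts di-ortho-substituted phenols at room temperature. It sets out from 6: bromine–lithium exchange and B(OMe)3 as in step 4, but with aqueous work-up at pH 7 in place of the peroxide, should give [3,5-bis(dimethoxymethyl)-4-fluorophenyl]boronic acid F4. Coupling of F4 with 20 using Cu(OAc)2 (divalent copper, 1 equiv), pyridine and 4 Å molecular sieves in CH2Cl2 under air comes back to the route at 21.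

3. Step 13 (union of the two halves). The ring D phenoxide carries a bulky ortho aryloxy group and may attack slowly. Aryloxide exchange at the two formyl-flanked ether carbons of 15, and hydrolysis of the doubly activated C–F bond by carbonate and traces of water, could then compete. The fallback removes the stoichiometric base. It sets out from 22, which is silylated (Me3SiCl, Et3N, CH2Cl2) to the trimethylsilyl ether of the D–E phenol F5. F5 and 15 are then joined with catalytic CsF in DMF at rt; each substitution releases the fluoride that desilylates the next molecule of F5, so only a catalytic amount of phenoxide is present and no carbonate. This comes back to the route at 23, which is hydrolysed to 24 as in step 13.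

Further compounds

F1 | step 16 | deca(1-hydroxyethyl) heptamer: every formyl group of 27 converted into CH(OH)CH3, stereoisomer mixture | COc1cc(C(C)O)c(Oc2cc(C(C)O)c(Oc3cc(C(C)O)c(Oc4cc(OC)c(OC)c(OC)c4Oc4cc(C(C)O)c(Oc5cc(C(C)O)c(Oc6cc(OC)c(OC)c(OC)c6)c(C(C)O)c5)c(C(C)O)c4)c(C(C)O)c3)c(C(C)O)c2)c(C(C)O)c1
F2 | step 16 | decaacetyl heptamer: every formyl group of 27 replaced by acetyl | COc1cc(C(C)=O)c(Oc2cc(C(C)=O)c(Oc3cc(C(C)=O)c(Oc4cc(OC)c(OC)c(OC)c4Oc4cc(C(C)=O)c(Oc5cc(C(C)=O)c(Oc6cc(OC)c(OC)c(OC)c6)c(C(C)=O)c5)c(C(C)=O)c4)c(C(C)=O)c3)c(C(C)=O)c2)c(C(C)=O)c1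
F3 | step 16 | decaacetate heptamer: every formyl group of 27 replaced by acetoxy | COc1cc(OC(C)=O)c(Oc2cc(OC(C)=O)c(Oc3cc(OC(C)=O)c(Oc4cc(OC)c(OC)c(OC)c4Oc4cc(OC(C)=O)c(Oc5cc(OC(C)=O)c(Oc6cc(OC)c(OC)c(OC)c6)c(OC(C)=O)c5)c(OC(C)=O)c4)c(OC(C)=O)c3)c(OC(C)=O)c2)c(OC(C)=O)c1
F4 | step 11 | [3,5-bis(dimethoxymethyl)-4-fluorophenyl]boronic acid | OB(O)c1cc(C(OC)OC)c(F)c(C(OC)OC)c1
F5 | step 13 | {2-[3,5-bis(dimethoxymethyl)-4-fluorophenoxy]-3,4,5-trimethoxyphenoxy}trimethylsilane | COc1cc(O[Si](C)(C)C)c(Oc2cc(C(OC)OC)c(F)c(C(OC)OC)c2)c(OC)c1OC
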